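**Retrosynthetic overview**

1. 17 ⇒ 16 (O-desilylation) ⇒ rac-14. The cut is the bond between naphthalene C-8 and the spiro carbon (C-3 of the isoindolin-1-one). In the forward sense, acid triggers loss of a 2-pyridylthio group, a planar aryloxy-N-acyliminium ion forms, and a chiral phosphoric acid controls an enantioselective peri Friedel–Crafts closure, so the step is stereoconvergent.
2. Enabling feature: the spiro carbon bears N and O, so it is a carboxyl-level carbon that ionises to a planar cation. Its partner, naphthalene C-8, is the α-carbon ortho to the 7-OH (C-1 of a 2-naphthol, the most nucleophilic ring position) and is also peri to the C-1 oxygen. The one-atom O bridge therefore already holds both carbons in contact inside the future 2H-naphtho[1,8-bc]furan ring.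
3. rac-14 ⇒ 12 (C-3 carbanion plus dipyridyl disulfide) ⇒ hydroxylactam 10 + naphthol 5 (C-3–O bond, Mitsunobu).
4. 10 ⇒ amide 8 (directed ortho-metalation/DMF, which fixes the OMe/C-3/C=O 1,2,3-pattern) ⇒ 6 + 7. 5 ⇒ 1,7-dimethoxynaphthalene 1 (C-3-selective C–H borylation, methylation, demethylation, 7-O-silylation).
5. Ring order: the naphthalene is bought, the γ-lactam of the isoindolinone is closed in step 6, and the spiro naphtho[1,8-bc]furan ring is closed in step 10.

Key step: step 10

Numbering used: the naphthalene has the ether O on C-1, methyl on C-3 and phenol O on C-7. The isoindolinone has C-1 = C=O, N-2, C-3 = future spiro carbon and C-4 = C–OMe.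

Assumption: the sense of induction of a BINOL-derived phosphoric acid in this new ion-pair closure cannot be derived from precedent. The (R)-acid is written, and its mirror image is used if a trial run shows the opposite sense. The spiro N,O-ketal is taken to be configurationally stable near neutrality, so nothing strongly acidic or basic follows step 10.

**Step 1**
Reactants: 1 1,7-dimethoxynaphthalene
Product: 2 2-(4,6-dimethoxynaphthalen-2-yl)-4,4,5,5-tetramethyl-1,3,2-dioxaborolane (boron on C-3 of 1)
Conditions: B2pin2 (1.0 equiv), [Ir(OMe)(cod)]2 (1.5 mol %), dtbpy (3 mol %), THF, 80 °C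
Reagents that add atoms: bis(pinacolato)diboron, CC1(C)OB(OC1(C)C)B1OC(C)(C)C(C)(C)O1
Why: Iridium-catalysed aromatic C–H borylation is sterically governed, and C-3 is the only β-C–H of 1 without an ortho substituent (C-2, C-6 and C-8 flank a methoxy group, C-4 and C-5 are peri-hindered α-positions), so the boron should enter at C-3.

**Step 2**
Reactants: 2 2-(4,6-dimethoxynaphthalen-2-yl)-4,4,5,5-tetramethyl-1,3,2-dioxaborolane
Product: 3 1,7-dimethoxy-3-methylnaphthalene
Conditions: MeI (1.5 equiv), Pd2(dba)3 (2.5 mol %), P(o-tol)3 (10 mol %), K2CO3 (2 equiv), DMF/H2O 9:1, 60 °C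
Reagents that add atoms: iodomethane, CI
Why: Suzuki–Miyaura cross-coupling of the aryl pinacol boronate with iodomethane turns the C–B bond into the C-3 methyl group, and the aryl methyl ethers are inert to Pd(0) and carbonate.

**Step 3**
Reactants: 3 1,7-dimethoxy-3-methylnaphthalene
Product: 4 3-methylnaphthalene-1,7-diol
Conditions: BBr3 (2.5 equiv), CH2Cl2, −78 °C to rt; then H2O, 0 °C
Reagents that add atoms: none
Why: Boron tribromide ether cleavage (O-complexation, then SN2 attack of bromide on the methyl groups) frees both naphthols at a stage at which no other methyl ether is present, so the methoxy group of the target is never at risk.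

**Step 4**
Reactants: 4 3-methylnaphthalene-1,7-diol
Product: 5 7-[(tert-butyldimethylsilyl)oxy]-3-methylnaphthalen-1-ol
Conditions: TBSCl (1.0 equiv), imidazole (1.5 equiv), CH2Cl2/DMF, −40 to 0 °C
Reagents that add atoms: tert-butyldimethylsilyl chloride, CC(C)(C)[Si](C)(C)Cl
Why: Kinetically controlled silylation picks the unhindered β-hydroxyl at C-7, because the α-hydroxyl at C-1 is screened by the peri C-8–H, and so leaves free the oxygen that must become the furan oxygen.

**Step 5**
Reactants: 6 3-methoxybenzoyl chloride; 7 2-[(tert-butyldimethylsilyl)oxy]ethan-1-amine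
Product: 8 N-{2-[(tert-butyldimethylsilyl)oxy]ethyl}-3-methoxybenzamide
Conditions: Et3N (1.2 equiv), CH2Cl2, 0 °C to rt
Reagents that add atoms: none
Why: Schotten–Baumann-type N-acylation of the primary amine by the acid chloride is fast and leaves the silyl ether untouched.

**Step 6**
Reactants: 8 N-{2-[(tert-butyldimethylsilyl)oxy]ethyl}-3-methoxybenzamide
Product: 10 rac-2-{2-[(tert-butyldimethylsilyl)oxy]ethyl}-3-hydroxy-4-methoxyisoindolin-1-one, via dilithio amide 9 (not isolated)
Conditions: s-BuLi (2.2 equiv), TMEDA (2.2 equiv), THF, −78 °C; DMF (3 equiv), −78 °C to rt; H2O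
Reagents that add atoms: N,N-dimethylformamide, CN(C)C=O
Why: Directed ortho-metalation: the lithium amidate and the methoxy group cooperate to place the second lithium on the carbon between them, formylation with DMF and ring–chain tautomerism of the resulting 2-formylbenzamide close the γ-lactam, and the new C-3 centre is formed racemic, which is harmless because it is erased in step 10.

**Step 7**
Reactants: 10 rac-2-{2-[(tert-butyldimethylsilyl)oxy]ethyl}-3-hydroxy-4-methoxyisoindolin-1-one; 5 7-[(tert-butyldimethylsilyl)oxy]-3-methylnaphthalen-1-ol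
Product: 11 rac-2-{2-[(tert-butyldimethylsilyl)oxy]ethyl}-3-({7-[(tert-butyldimethylsilyl)oxy]-3-methylnaphthalen-1-yl}oxy)-4-methoxyisoindolin-1-one
Conditions: PPh3 (1.3 equiv), DIAD (1.3 equiv), toluene/THF, 0 °C to rt
Reagents that add atoms: none
Why: Mitsunobu reaction at a lactol-type hydroxyl, as in the Mitsunobu synthesis of aryl glycosides: the oxyphosphonium ion of the hydroxylactam is displaced by the only free and sufficiently acidic OH of 5 (C-1–OH), which makes the C-3–O bond under neutral conditions that avoid acid-induced C-arylation, and the centre stays racemic.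

**Step 8**
Reactants: 11 rac-2-{2-[(tert-butyldimethylsilyl)oxy]ethyl}-3-({7-[(tert-butyldimethylsilyl)oxy]-3-methylnaphthalen-1-yl}oxy)-4-methoxyisoindolin-1-one
Product: 12 rac-2-{2-[(tert-butyldimethylsilyl)oxy]ethyl}-3-[(7-hydroxy-3-methylnaphthalen-1-yl)oxy]-4-methoxyisoindolin-1-one
Conditions: Cs2CO3 (0.3 equiv), DMF/H2O 10:1, rt
Reagents that add atoms: none
Why: Chemoselective base-mediated desilylation: an aryl silyl ether is cleaved by carbonate far faster than an alkyl silyl ether because phenoxide is the better leaving group on silicon, and the base-stable N,O-acetal and lactam are untouched.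

**Step 9**
Reactants: 12 rac-2-{2-[(tert-butyldimethylsilyl)oxy]ethyl}-3-[(7-hydroxy-3-methylnaphthalen-1-yl)oxy]-4-methoxyisoindolin-1-one
Product: 14 rac-2-{2-[(tert-butyldimethylsilyl)oxy]ethyl}-3-[(7-hydroxy-3-methylnaphthalen-1-yl)oxy]-4-methoxy-3-(pyridin-2-ylsulfanyl)isoindolin-1-one, via dilithio naphtholate-carbanion 13 (not isolated)
Conditions: LDA (2.2 equiv), THF, −78 °C; 2,2'-dipyridyl disulfide (1.2 equiv), −78 to −40 °C; pH 7 buffer; Et3N-deactivated silica
Reagents that add atoms: 2,2'-dipyridyl disulfide, c1ccc(SSc2ccccn2)nc1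
Why: Sulfenylation of a stabilised carbanion with a disulfide: the first equivalent of LDA takes the phenol proton and the second the C-3–H (benzylic, α to N and O, anion delocalised into the lactam as an isoindololate), the soft carbanion attacks the S–S bond while the hard naphtholate does not, and the quaternary centre is formed racemic.

**Step 10**
Reactants: 14 rac-2-{2-[(tert-butyldimethylsilyl)oxy]ethyl}-3-[(7-hydroxy-3-methylnaphthalen-1-yl)oxy]-4-methoxy-3-(pyridin-2-ylsulfanyl)isoindolin-1-one
Product: 16 (S)-2-{2-[(tert-butyldimethylsilyl)oxy]ethyl}-3'-hydroxy-7-methoxy-7'-methylspiro[isoindoline-1,2'-naphtho[1,8-bc]furan]-3-one, via aryloxy-N-acyliminium ion 15 (not isolated)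
Conditions: (R)-3,3'-bis(2,4,6-triisopropylphenyl)-1,1'-binaphthyl-2,2'-diyl hydrogen phosphate (10 mol %), 4 Å MS, toluene (0.01 M), −30 °C; Et3N quench at −30 °C
Reagents that add atoms: none
Why: Proposed new method: the chiral phosphoric acid protonates the pyridine nitrogen of racemic 14, by far its most basic site, so that neutral pyridine-2-thione leaves (not the naphthol, whose ether oxygen stays unprotonated and whose loss would put a cation next to a pyridinium-thio group) and both enantiomers converge on the planar aryloxy-N-acyliminium ion 15, paired with the chiral phosphate. Naphthalene C-8, the α-carbon ortho to the free 7-OH and held in contact with the cationic carbon by the one-atom C-1–O bridge, attacks it, and the phosphate removes the proton of the Wheland intermediate, which restores the naphthol and the catalyst. The closest known reaction types are phosphoric-acid-catalysed N-acyliminium cyclisations and aza-Friedel–Crafts reactions of 2-naphthols with isoindolinone-derived iminium ions, remote activation of 2-pyridyl(thio) glycosyl donors, and peri Friedel–Crafts closures such as 1-naphthyl isocyanate to naphthostyril and 1-naphthylacetyl chloride to acenaphthenone. The five-membered 2H-naphtho[1,8-bc]furan ring closes 5-exo-trig with respect to the C=N+ bond (5-endo with respect to the C=O+ resonance form, which is why the peri precedents matter). The spiro carbon is the only new stereocentre, and its (S) configuration is set by the phosphate, which is hydrogen-bonded to the 7-OH and ion-paired with the cation and so shields one face of 15, while the stereocentre of 14 is erased, which makes the step stereoconvergent. The step needs C- over O-attack and ring closure over intermolecular arylation: O-adducts, phosphate adducts and thione re-addition are reversible, C-2 and C-6 cannot reach the cation, and high dilution with molecular sieves holds back dimerisation and hydrolysis.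

**Step 11**
Reactants: 16 (S)-2-{2-[(tert-butyldimethylsilyl)oxy]ethyl}-3'-hydroxy-7-methoxy-7'-methylspiro[isoindoline-1,2'-naphtho[1,8-bc]furan]-3-one
Product: 17 (S)-3'-hydroxy-2-(2-hydroxyethyl)-7-methoxy-7'-methylspiro[isoindoline-1,2'-naphtho[1,8-bc]furan]-3-one (target)
Conditions: HF·pyridine, excess pyridine, THF, 0 °C; pH 7 buffer
Reagents that add atoms: none
Why: Fluoride-driven Si–O cleavage (formation of the strong Si–F bond) in a pyridine-buffered medium stays near neutrality, so the acid- and base-sensitive spiro N,O-ketal is not ionised and the (S) centre is preserved.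

**Compound list**

1 | 1,7-dimethoxynaphthalene | COc1cccc2ccc(OC)cc12 | starting material
2 | 2-(4,6-dimethoxynaphthalen-2-yl)-4,4,5,5-tetramethyl-1,3,2-dioxaborolane | COc1cc(B2OC(C)(C)C(C)(C)O2)cc2ccc(OC)cc12 | intermediate
3 | 1,7-dimethoxy-3-methylnaphthalene | COc1cc(C)cc2ccc(OC)cc12 | intermediate
4 | 3-methylnaphthalene-1,7-diol | Oc1cc(C)cc2ccc(O)cc12 | intermediate
5 | 7-[(tert-butyldimethylsilyl)oxy]-3-methylnaphthalen-1-ol | Oc1cc(C)cc2ccc(O[Si](C)(C)C(C)(C)C)cc12 | intermediate
6 | 3-methoxybenzoyl chloride | COc1cccc(C(=O)Cl)c1 | starting material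
7 | 2-[(tert-butyldimethylsilyl)oxy]ethan-1-amine | NCCO[Si](C)(C)C(C)(C)C | starting material
8 | N-{2-[(tert-butyldimethylsilyl)oxy]ethyl}-3-methoxybenzamide | COc1cccc(C(=O)NCCO[Si](C)(C)C(C)(C)C)c1 | intermediate
9 | C-2,N-dilithio derivative of 8 (not isolated) | [Li]c1c(OC)cccc1C(=O)N([Li])CCO[Si](C)(C)C(C)(C)C | intermediate
10 | rac-2-{2-[(tert-butyldimethylsilyl)oxy]ethyl}-3-hydroxy-4-methoxyisoindolin-1-one | COc1cccc2c1C(O)N(CCO[Si](C)(C)C(C)(C)C)C2=O | intermediate
11 | rac-2-{2-[(tert-butyldimethylsilyl)oxy]ethyl}-3-({7-[(tert-butyldimethylsilyl)oxy]-3-methylnaphthalen-1-yl}oxy)-4-methoxyisoindolin-1-one | COc1cccc2c1C(Oc1cc(C)cc3ccc(O[Si](C)(C)C(C)(C)C)cc13)N(CCO[Si](C)(C)C(C)(C)C)C2=O | intermediate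
12 | rac-2-{2-[(tert-butyldimethylsilyl)oxy]ethyl}-3-[(7-hydroxy-3-methylnaphthalen-1-yl)oxy]-4-methoxyisoindolin-1-one | COc1cccc2c1C(Oc1cc(C)cc3ccc(O)cc13)N(CCO[Si](C)(C)C(C)(C)C)C2=O | intermediate
13 | O-7,C-3-dilithio derivative of 12 (not isolated) | COc1cccc2c1C([Li])(Oc1cc(C)cc3ccc(O[Li])cc13)N(CCO[Si](C)(C)C(C)(C)C)C2=O | intermediate
14 | rac-2-{2-[(tert-butyldimethylsilyl)oxy]ethyl}-3-[(7-hydroxy-3-methylnaphthalen-1-yl)oxy]-4-methoxy-3-(pyridin-2-ylsulfanyl)isoindolin-1-one | COc1cccc2c1C(Oc1cc(C)cc3ccc(O)cc13)(Sc1ccccn1)N(CCO[Si](C)(C)C(C)(C)C)C2=O | intermediate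
15 | 2-{2-[(tert-butyldimethylsilyl)oxy]ethyl}-3-[(7-hydroxy-3-methylnaphthalen-1-yl)oxy]-4-methoxy-1-oxo-1H-isoindol-2-ium, ion-paired with the chiral phosphate (not isolated) | COc1cccc2c1C(Oc1cc(C)cc3ccc(O)cc13)=[N+](CCO[Si](C)(C)C(C)(C)C)C2=O | intermediate
16 | (S)-2-{2-[(tert-butyldimethylsilyl)oxy]ethyl}-3'-hydroxy-7-methoxy-7'-methylspiro[isoindoline-1,2'-naphtho[1,8-bc]furan]-3-one | COc1cccc2c1[C@]1(Oc3cc(C)cc4ccc(O)c1c34)N(CCO[Si](C)(C)C(C)(C)C)C2=O | intermediate
17 | (S)-3'-hydroxy-2-(2-hydroxyethyl)-7-methoxy-7'-methylspiro[isoindoline-1,2'-naphtho[1,8-bc]furan]-3-one | COc1cccc2c1[C@]1(Oc3cc(C)cc4ccc(O)c1c34)N(CCO)C2=O | target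

**Step count**

Total step count: 11. Longest linear sequence: 9 steps (1, 2, 3, 4, 7, 8, 9, 10, 11).

**Steps most likely to fail**

**Step 10 (Proposed new method).** Several processes could defeat it:
- The strained peri closure may be slower than return of the ion pair (re-addition of thione or phosphate) or its hydrolysis.
- The closure may occur without facial discrimination.
- The liberated thione may tie up the catalyst by hydrogen bonding.
- The acid may re-ionise the product and erode its configuration.

The fallback sets out from 12 and comes back at 17. Ortho-selective bromination of the free 2-naphthol unit (NBS, cat. i-Pr2NH, CH2Cl2, −78 °C) should give the 8-bromo-7-hydroxynaphthyl ether F1. Silylation (TIPSOTf, 2,6-lutidine) should give its triisopropylsilyl ether F2. A palladium-catalysed enantioselective intramolecular α-arylation follows (Pd(0), bulky chiral N-heterocyclic carbene, NaOt-Bu, toluene). This reaction type is known for 3-alkoxy-3-aryloxindoles. It deprotonates C-3 to the planar isoindolinone anion, so it is again stereoconvergent, and it forms the same C-8–C-3 bond by reductive elimination from a six-membered palladacycle. The product is the bis-silylated spiro compound F3, which is (R) by the CIP rules because O–Si outranks O–CH3 but has the same spatial arrangement as 16. HF·pyridine then removes both silyl groups and gives 17.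

**Step 9.** The crowded carbanion may fail to capture the disulfide, or the liberated thiolate may attack the product at sulfur and reverse the sulfenylation. The fallback sets out from 10 and comes back at 14. It reverses the order in which S and O are introduced. Amidoalkylation of 2-mercaptopyridine by 10 (cat. camphorsulfonic acid, 4 Å MS, CH2Cl2) should give the 3-(pyridin-2-ylsulfanyl)lactam F4. Deprotonation (LDA, −78 °C) and chlorination with hexachloroethane should give the 3-chloro-3-(pyridin-2-ylsulfanyl)lactam F5. This is added cold to the sodium salt of 5 (NaH, THF) and should give the bis-silylated thio-orthoamide F6 by substitution through the sulfur-stabilised iminium ion. The carbonate desilylation of step 8 then gives 14.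

**Step 7.** The oxyphosphonium ion may ionise and be captured by the hydrazide anion or by a ring carbon (C-2 or C-4) of the naphthol instead of its oxygen. The fallback sets out from 10 and comes back at 11. SOCl2 with 2,6-lutidine (CH2Cl2, 0 °C) should give the 3-chlorolactam F7. This is added to the preformed sodium salt of 5 (NaH, THF/DMF, −40 °C). This is a Williamson-type O-alkylation of a hard naphthoxide in a dipolar aprotic medium.

**Further compounds**

F1 | step 10 | rac-3-[(8-bromo-7-hydroxy-3-methylnaphthalen-1-yl)oxy]-2-{2-[(tert-butyldimethylsilyl)oxy]ethyl}-4-methoxyisoindolin-1-one | COc1cccc2c1C(Oc1cc(C)cc3ccc(O)c(Br)c13)N(CCO[Si](C)(C)C(C)(C)C)C2=O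
F2 | step 10 | rac-3-({8-bromo-3-methyl-7-[(triisopropylsilyl)oxy]naphthalen-1-yl}oxy)-2-{2-[(tert-butyldimethylsilyl)oxy]ethyl}-4-methoxyisoindolin-1-one | COc1cccc2c1C(Oc1cc(C)cc3ccc(O[Si](C(C)C)(C(C)C)C(C)C)c(Br)c13)N(CCO[Si](C)(C)C(C)(C)C)C2=O
F3 | step 10 | (R)-2-{2-[(tert-butyldimethylsilyl)oxy]ethyl}-7-methoxy-7'-methyl-3'-[(triisopropylsilyl)oxy]spiro[isoindoline-1,2'-naphtho[1,8-bc]furan]-3-one | COc1cccc2c1[C@]1(Oc3cc(C)cc4ccc(O[Si](C(C)C)(C(C)C)C(C)C)c1c34)N(CCO[Si](C)(C)C(C)(C)C)C2=O
F4 | step 9 | rac-2-{2-[(tert-butyldimethylsilyl)oxy]ethyl}-4-methoxy-3-(pyridin-2-ylsulfanyl)isoindolin-1-one | COc1cccc2c1C(Sc1ccccn1)N(CCO[Si](C)(C)C(C)(C)C)C2=O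
F5 | step 9 | rac-2-{2-[(tert-butyldimethylsilyl)oxy]ethyl}-3-chloro-4-methoxy-3-(pyridin-2-ylsulfanyl)isoindolin-1-one | COc1cccc2c1C(Cl)(Sc1ccccn1)N(CCO[Si](C)(C)C(C)(C)C)C2=O
F6 | step 9 | rac-2-{2-[(tert-butyldimethylsilyl)oxy]ethyl}-3-({7-[(tert-butyldimethylsilyl)oxy]-3-methylnaphthalen-1-yl}oxy)-4-methoxy-3-(pyridin-2-ylsulfanyl)isoindolin-1-one | COc1cccc2c1C(Oc1cc(C)cc3ccc(O[Si](C)(C)C(C)(C)C)cc13)(Sc1ccccn1)N(CCO[Si](C)(C)C(C)(C)C)C2=O
F7 | step 7 | rac-2-{2-[(tert-butyldimethylsilyl)oxy]ethyl}-3-chloro-4-methoxyisoindolin-1-one | COc1cccc2c1C(Cl)N(CCO[Si](C)(C)C(C)(C)C)C2=O
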